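At early times the reagent dosed into the flask finds substrate and no intermediate A yet, and the reckoning hangs on how that changes.

    reagent + intermediate A → intermediate B (k1 = 164 /M/s)
    intermediate B → product (k2 = 0.278 /s)
    substrate + reagent → intermediate A (k3 = 392 /M/s)

substrate 5.0 × 10⁻⁴ M; reagent 0.800 equiv (fed, over 20 s); time 3.0 min

1. why nothing more happens at 3.0 min, or that something still does (the reagent has run out first / all of the substrate has reacted / it is still moving)
2. part of the substrate gone at 3.0 min
3. the product standing at 3.0 min, as a percentage of the substrate charged

- the reaction counts as stopped when no species that holds the substrate changes by six tenths of a point or more over the second half of the time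
- run time (flask): 3.0 min

My first guess lets each reagent take one substrate, which leaves a fraction x = 0.200 of the substrate and no product. My objection is that intermediate A competes for the reagent. Both steps that use reagent are first order in it, so [reagent] cancels from their ratio, and what stays constant is the selectivity factor κ, the rate constant for intermediate A over that for substrate, 164 /M/s over 392 /M/s, or 0.418. With y = [intermediate A] as a fraction of the substrate charged, and e the equivalents of reagent used:

dy/dx = −1 + κy/x, so y = (x^κ − x)/(1 − κ)

2(1 − x) − y = e

x^κ = (1 − κ)(2 − e) − (1 − 2κ)x

Putting each x into the right side gives 0.378, 0.339, 0.347, 0.346. So y = 50.8%, conversion is 65.4% and product 14.6%.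

My second doubt is whether reagent and intermediate B are really used up in time. At these amounts reagent decays at 0.109 /s, which gives 17.5 lifetimes after the feed, and intermediate B has a half-life of 2.49 s.

The forecast answers that the reagent has run out first, with 65.4% of the substrate gone and 14.6% product, holding that the steps are “both first order in reagent, so the selectivity doesn't depend on the feed profile”.

In the flask the reagent has run out first, with 0% of its charge left, 65.4% of the substrate gone and 14.6% product. At 0.237 min the flask uses reagent on substrate 5.4 times as fast as on intermediate A, and by 3.00 min the ratio [substrate]/(κ[intermediate A]) has fallen to 1.63, with 50.8% standing as intermediate A. For the neighbour flask with 1.40 equiv of reagent, the same line with κ, run twice from x = 0, gives 7.37% substrate, and that flask holds 7.42%.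

The constants used here are those of an exercise.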